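**Retrosynthetic overview**
- The target is opened at C3–C4. C3 carries the only free hydroxyl and sits between the C2 methylene and the alkene carbon C4 of the ten-membered carbocycle (ring A), so it is formed last from a C3 aldehyde and a C4 (E)-alkenyl iodide.
- The iodo-aldehyde 23 comes from alkyne 19 by syn-hydrostannation/iodination at C4≡C5; the C3 aldehyde is released from a silyl ether.
- C6–C7 and the C6, C7 stereocentres come from a chromium Barbier allylation of ynal 17 with the 3-(bromomethyl)butenolide 13, which also produces the α-methylene-γ-lactone (ring B, trans-fused at C7–C8).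
- Butenolide 13 comes from ring-closing metathesis of acrylate 12; C8 is taken from (S)-epichlorohydrin, and the E C1=C10 alkene from carboalumination/ethylene oxide.
- Ring order: the five-membered lactone ring B first (step 7), the ten-membered ring A last (step 15).

Key step: step 15

Remark: germacrane locants are used throughout (C12 lactone carbonyl, C13 exocyclic methylene, C14 methyl on C10, C15 acyloxymethyl on C4). The CIP label at C6 (S in 18–23, R in 24) and at C7 (S in 18, R from 19 on) changes through priority changes only; no bond to these centres is broken after step 10.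

**Step 1**
Reactants: 1 (S)-2-(chloromethyl)oxirane; 2 ethynyltrimethylsilane
Product: 3 (S)-1-chloro-5-(trimethylsilyl)pent-4-yn-2-ol
Conditions: 2, n-BuLi, THF, −78 °C; BF3·OEt2; then 1, −78 °C; aq. NH4Cl
Reagents that add atoms: none
Why: Boron-trifluoride-promoted SN2 opening of the epoxide by the lithium acetylide at the unsubstituted ring carbon leaves the chiral-pool stereocentre (future C8) and the chloride untouched.

**Step 2**
Reactants: 3 (S)-1-chloro-5-(trimethylsilyl)pent-4-yn-2-ol
Product: 5 (S)-2-(prop-2-yn-1-yl)oxirane, via (S)-trimethyl[3-(oxiran-2-yl)prop-1-yn-1-yl]silane 4 (not isolated)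
Conditions: K2CO3, MeOH, 0 °C to rt; extracted into pentane/Et2O and used as a concentrated solution (volatile)
Reagents that add atoms: none
Why: Intramolecular Williamson closure of the chlorohydrin gives the terminal epoxide without breaking the C8–O bond, and methanolic carbonate then cleaves the alkynyl C–Si bond.

**Step 3**
Reactants: 5 (S)-2-(prop-2-yn-1-yl)oxirane
Product: 6 (S)-hex-1-en-5-yn-3-ol
Conditions: trimethylsulfonium iodide (3 equiv), n-BuLi (2.9 equiv), THF, −10 °C; then 5, −10 °C to rt
Reagents that add atoms: trimethylsulfonium iodide, C[S+](C)C.[I-]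
Why: Sulfonium-ylide one-carbon homologation of a terminal epoxide to an allylic alcohol (ylide opening at CH2, then base-induced loss of dimethyl sulfide); C8 is not involved and the ylide is too weak a base to metalate the alkyne.

**Step 4**
Reactants: 6 (S)-hex-1-en-5-yn-3-ol
Product: 9 (3S,5E)-5-methylocta-1,5-diene-3,8-diol, via dimethylalkenylalane 7 (not isolated), via lithium alkenylalanate 8 (not isolated)
Conditions: AlMe3 (3.5 equiv), Cp2ZrCl2 (0.3 equiv), CH2Cl2, 0 °C to rt; volatiles removed; THF, n-BuLi (2.2 equiv), −78 to 0 °C; ethylene oxide (5 equiv), −78 °C to rt; aq. Rochelle salt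
Reagents that add atoms: trimethylaluminium, C[Al](C)C; ethylene oxide, C1CO1
Why: Zirconium-catalysed carboalumination (Negishi) adds methyl and aluminium syn across the terminal alkyne with methyl on the internal carbon, which fixes the E C1=C10 geometry, and the alanate opens ethylene oxide with retention at the alkenyl carbon to deliver C2–C3.

**Step 5**
Reactants: 9 (3S,5E)-5-methylocta-1,5-diene-3,8-diol
Product: 10 (3S,5E)-8-[(tert-butyldiphenylsilyl)oxy]-5-methylocta-1,5-dien-3-ol
Conditions: TBDPSCl (1.05 equiv), imidazole, CH2Cl2, −20 to 0 °C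
Reagents that add atoms: tert-butyl(chloro)diphenylsilane, CC(C)(C)[Si](Cl)(c1ccccc1)c1ccccc1
Why: The bulky silyl chloride should react selectively at the primary C3 hydroxyl and leave the secondary allylic C8 hydroxyl free.

**Step 6**
Reactants: 10 (3S,5E)-8-[(tert-butyldiphenylsilyl)oxy]-5-methylocta-1,5-dien-3-ol; 11 2-(bromomethyl)prop-2-enoic acid
Product: 12 (3S,5E)-8-[(tert-butyldiphenylsilyl)oxy]-5-methylocta-1,5-dien-3-yl 2-(bromomethyl)prop-2-enoate
Conditions: DCC (1.2 equiv), DMAP (5 mol %), CH2Cl2, −10 to 0 °C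
Reagents that add atoms: none
Why: Steglich esterification of the secondary allylic alcohol proceeds with retention at C8 (the C–O bond is not broken); low temperature and low DMAP loading limit attack on the allylic bromide.

**Step 7**
Reactants: 12 (3S,5E)-8-[(tert-butyldiphenylsilyl)oxy]-5-methylocta-1,5-dien-3-yl 2-(bromomethyl)prop-2-enoate
Product: 13 (5S)-3-(bromomethyl)-5-[(2E)-5-[(tert-butyldiphenylsilyl)oxy]-2-methylpent-2-en-1-yl]furan-2(5H)-one
Conditions: second-generation Hoveyda–Grubbs catalyst, RuCl2(H2IMes)(=CH-C6H4-2-OiPr) (5 mol %), CH2Cl2 (0.01 M), 40 °C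
Reagents that add atoms: none
Why: Ring-closing metathesis between the vinyl group and the acrylate closes the five-membered butenolide (C7=C11) with loss of ethene; the trisubstituted C1=C10 alkene cannot close a favourable ring and the phosphine-free catalyst tolerates the allylic bromide.

**Step 8**
Reactants: 14 but-2-yne-1,4-diol; 15 3-methylbutanoyl chloride (isovaleryl chloride)
Product: 16 4-hydroxybut-2-yn-1-yl 3-methylbutanoate
Conditions: 14 (5 equiv), 15 (1 equiv), pyridine, THF, 0 °C
Reagents that add atoms: none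
Why: Mono-acylation of the symmetrical diol is favoured statistically by the excess of diol, which is removed by aqueous extraction.

**Step 9**
Reactants: 16 4-hydroxybut-2-yn-1-yl 3-methylbutanoate
Product: 17 4-oxobut-2-yn-1-yl 3-methylbutanoate
Conditions: Dess–Martin periodinane (1.2 equiv), CH2Cl2, 0 °C to rt; used promptly
Reagents that add atoms: none
Why: Dess–Martin oxidation converts the propargylic alcohol into the ynal under neutral conditions that leave the ester intact.

**Step 10**
Reactants: 13 (5S)-3-(bromomethyl)-5-[(2E)-5-[(tert-butyldiphenylsilyl)oxy]-2-methylpent-2-en-1-yl]furan-2(5H)-one; 17 4-oxobut-2-yn-1-yl 3-methylbutanoate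
Product: 18 (4S)-4-[(2S,3S)-2-[(2E)-5-[(tert-butyldiphenylsilyl)oxy]-2-methylpent-2-en-1-yl]-4-methylidene-5-oxooxolan-3-yl]-4-hydroxybut-2-yn-1-yl 3-methylbutanoate
Conditions: CrCl2 (3 equiv), THF, 0 °C to rt; 13 and 17 added together; aq. NH4Cl
Reagents that add atoms: none
Why: Nozaki–Hiyama-type chromium Barbier allylation, known for 3-(bromomethyl)butenolides: the allylchromium adds through ring carbon C7 in a Zimmerman–Traxler chair on the face anti to the C8 side chain (trans-lactone, sets C7) with the alkynyl group equatorial against the E-locked allyl unit (anti adduct, sets C6), and regenerates the exocyclic methylene.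

**Step 11**
Reactants: 18 the C6 propargylic alcohol from step 10; 15 3-methylbutanoyl chloride
Product: 19 (1S)-1-[(2S,3R)-2-[(2E)-5-[(tert-butyldiphenylsilyl)oxy]-2-methylpent-2-en-1-yl]-4-methylidene-5-oxooxolan-3-yl]but-2-yne-1,4-diyl bis(3-methylbutanoate)
Conditions: 15 (1.5 equiv), pyridine, DMAP (cat.), CH2Cl2, 0 °C
Reagents that add atoms: none
Why: Acylation of the secondary propargylic alcohol occurs at oxygen with retention at C6 and is expected to outrun translactonisation.

**Step 12**
Reactants: 19 the bis(3-methylbutanoate) alkyne from step 11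
Product: 21 (1S,2E)-1-[(2S,3R)-2-[(2E)-5-[(tert-butyldiphenylsilyl)oxy]-2-methylpent-2-en-1-yl]-4-methylidene-5-oxooxolan-3-yl]-3-iodobut-2-ene-1,4-diyl bis(3-methylbutanoate), via C4 tributylstannyl alkene 20 (not isolated)
Conditions: Bu3SnH (1.2 equiv, slow addition), PdCl2(PPh3)2 (3 mol %), THF, 0 °C; then I2 (1.3 equiv), CH2Cl2, 0 °C; aq. Na2S2O3/KF
Reagents that add atoms: iodine, II; tributyltin hydride, CCCC[SnH](CCCC)CCCC (tin of 20 only)
Why: Palladium-catalysed hydrostannation is a syn addition that should place tin on the less hindered alkyne carbon C4 (next to the CH2O group, remote from the branched C6), and iododestannylation proceeds with retention to give the E-iodoalkene with C6 and C15 cis.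

**Step 13**
Reactants: 21 the alkenyl iodide silyl ether from step 12
Product: 22 (1S,2E)-1-[(2S,3R)-2-[(2E)-5-hydroxy-2-methylpent-2-en-1-yl]-4-methylidene-5-oxooxolan-3-yl]-3-iodobut-2-ene-1,4-diyl bis(3-methylbutanoate)
Conditions: HF·pyridine, pyridine, THF, 0 °C to rt
Reagents that add atoms: none
Why: Buffered fluoride cleaves the primary silyl ether and leaves the two isovalerates, the methylene lactone and the alkenyl iodide untouched.

**Step 14**
Reactants: 22 the C3 primary alcohol from step 13
Product: 23 (1S,2E)-3-iodo-1-[(2S,3R)-4-methylidene-2-[(2E)-2-methyl-5-oxopent-2-en-1-yl]-5-oxooxolan-3-yl]but-2-ene-1,4-diyl bis(3-methylbutanoate)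
Conditions: Dess–Martin periodinane (1.3 equiv), NaHCO3, CH2Cl2, 0 °C; filtered through a short silica pad and used at once
Reagents that add atoms: none
Why: Bicarbonate-buffered Dess–Martin oxidation gives the β,γ-unsaturated C3 aldehyde without moving the C1=C10 double bond into conjugation.

**Step 15**
Reactants: 23 the C3 aldehyde / C4 (E)-alkenyl iodide from step 14
Product: 24 (1(10)E,3R,4E,6R,7R,8S)-3-hydroxy-6,15-bis[(3-methylbutanoyl)oxy]germacra-1(10),4,11(13)-trien-12,8-olide (target)
Conditions: CrCl2 (10 equiv), (S)-N-[2-(4-isopropyl-4,5-dihydrooxazol-2-yl)-6-methylphenyl]methanesulfonamide (11 equiv), Et3N (11 equiv), THF, rt; NiCl2 (0.5 equiv); 23 added by syringe pump over 12 h to a final 0.002 M, rt; aq. work-up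
Reagents that add atoms: none
Why: CrCl2 reduces NiCl2 to zerovalent nickel, which inserts into the C4–I bond with retention of the alkene geometry; transmetalation gives an alkenyl species of trivalent chromium that adds only to the C3 aldehyde (Nozaki–Hiyama–Kishi reaction in its known macrocyclisation mode for medium-ring allylic alcohols). Ring A, the ten-membered carbocycle, closes by 10-exo-trig attack of C4 on the C3 carbonyl, the C=O lying outside the new ring. The new C3 stereocentre (3R) is to be controlled by the chiral sulfonamide–oxazoline ligand on chromium together with the conformational bias of the trans-fused lactone and the E alkenes in the tether; the sense of induction of the (S)-ligand is not predicted here and must be checked on the first run, with the antipode used if the pairing is mismatched. The step needs chemoselectivity for the aldehyde over the two isovalerates and the methylene lactone, which the weakly basic alkenylchromium provides, and E geometry at C4=C5, which is already fixed in the iodide. Slow addition at high dilution favours ring closure over dimerisation, and a low nickel loading limits ionisation of the allylic C6 ester and loss of the C15 acyloxy group to an allene.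

**Compound list**
1 | (S)-2-(chloromethyl)oxirane, (S)-epichlorohydrin | ClC[C@@H]1CO1 | starting material
2 | ethynyltrimethylsilane | C#C[Si](C)(C)C | starting material
3 | (S)-1-chloro-5-(trimethylsilyl)pent-4-yn-2-ol | C[Si](C)(C)C#CC[C@H](O)CCl | intermediate
4 | (S)-trimethyl[3-(oxiran-2-yl)prop-1-yn-1-yl]silane | C[Si](C)(C)C#CC[C@H]1CO1 | intermediate (not isolated)
5 | (S)-2-(prop-2-yn-1-yl)oxirane | C#CC[C@H]1CO1 | intermediate
6 | (S)-hex-1-en-5-yn-3-ol | C=C[C@@H](O)CC#C | intermediate
7 | dimethylalkenylalane of 6 (O-dimethylaluminium alkoxide, E C–Al) | C=C[C@@H](O[Al](C)C)C/C(C)=C/[Al](C)C | intermediate (not isolated)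
8 | lithium butyl(dimethyl)alkenylalanate of 7 | [Li+].C=C[C@@H](O[Al](C)C)C/C(C)=C/[Al-](C)(C)CCCC | intermediate (not isolated)
9 | (3S,5E)-5-methylocta-1,5-diene-3,8-diol | C=C[C@@H](O)C/C(C)=C/CCO | intermediate
10 | (3S,5E)-8-[(tert-butyldiphenylsilyl)oxy]-5-methylocta-1,5-dien-3-ol | C=C[C@@H](O)C/C(C)=C/CCO[Si](c1ccccc1)(c1ccccc1)C(C)(C)C | intermediate
11 | 2-(bromomethyl)prop-2-enoic acid | C=C(CBr)C(=O)O | starting material
12 | (3S,5E)-8-[(tert-butyldiphenylsilyl)oxy]-5-methylocta-1,5-dien-3-yl 2-(bromomethyl)prop-2-enoate | C=C[C@@H](OC(=O)C(=C)CBr)C/C(C)=C/CCO[Si](c1ccccc1)(c1ccccc1)C(C)(C)C | intermediate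
13 | (5S)-3-(bromomethyl)-5-[(2E)-5-[(tert-butyldiphenylsilyl)oxy]-2-methylpent-2-en-1-yl]furan-2(5H)-one | O=C1O[C@@H](C/C(C)=C/CCO[Si](c2ccccc2)(c2ccccc2)C(C)(C)C)C=C1CBr | intermediate
14 | but-2-yne-1,4-diol | OCC#CCO | starting material
15 | 3-methylbutanoyl chloride (isovaleryl chloride) | CC(C)CC(Cl)=O | starting material
16 | 4-hydroxybut-2-yn-1-yl 3-methylbutanoate | OCC#CCOC(=O)CC(C)C | intermediate
17 | 4-oxobut-2-yn-1-yl 3-methylbutanoate | O=CC#CCOC(=O)CC(C)C | intermediate
18 | (4S)-4-[(2S,3S)-2-[(2E)-5-[(tert-butyldiphenylsilyl)oxy]-2-methylpent-2-en-1-yl]-4-methylidene-5-oxooxolan-3-yl]-4-hydroxybut-2-yn-1-yl 3-methylbutanoate | C=C1C(=O)O[C@@H](C/C(C)=C/CCO[Si](c2ccccc2)(c2ccccc2)C(C)(C)C)[C@@H]1[C@H](O)C#CCOC(=O)CC(C)C | intermediate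
19 | (1S)-1-[(2S,3R)-2-[(2E)-5-[(tert-butyldiphenylsilyl)oxy]-2-methylpent-2-en-1-yl]-4-methylidene-5-oxooxolan-3-yl]but-2-yne-1,4-diyl bis(3-methylbutanoate) | C=C1C(=O)O[C@@H](C/C(C)=C/CCO[Si](c2ccccc2)(c2ccccc2)C(C)(C)C)[C@@H]1[C@H](OC(=O)CC(C)C)C#CCOC(=O)CC(C)C | intermediate
20 | (1S,2E)-1-[(2S,3R)-2-[(2E)-5-[(tert-butyldiphenylsilyl)oxy]-2-methylpent-2-en-1-yl]-4-methylidene-5-oxooxolan-3-yl]-3-(tributylstannyl)but-2-ene-1,4-diyl bis(3-methylbutanoate) | C=C1C(=O)O[C@@H](C/C(C)=C/CCO[Si](c2ccccc2)(c2ccccc2)C(C)(C)C)[C@@H]1[C@H](OC(=O)CC(C)C)/C=C(/[Sn](CCCC)(CCCC)CCCC)COC(=O)CC(C)C | intermediate (not isolated)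
21 | (1S,2E)-1-[(2S,3R)-2-[(2E)-5-[(tert-butyldiphenylsilyl)oxy]-2-methylpent-2-en-1-yl]-4-methylidene-5-oxooxolan-3-yl]-3-iodobut-2-ene-1,4-diyl bis(3-methylbutanoate) | C=C1C(=O)O[C@@H](C/C(C)=C/CCO[Si](c2ccccc2)(c2ccccc2)C(C)(C)C)[C@@H]1[C@H](OC(=O)CC(C)C)/C=C(/I)COC(=O)CC(C)C | intermediate
22 | (1S,2E)-1-[(2S,3R)-2-[(2E)-5-hydroxy-2-methylpent-2-en-1-yl]-4-methylidene-5-oxooxolan-3-yl]-3-iodobut-2-ene-1,4-diyl bis(3-methylbutanoate) | C=C1C(=O)O[C@@H](C/C(C)=C/CCO)[C@@H]1[C@H](OC(=O)CC(C)C)/C=C(/I)COC(=O)CC(C)C | intermediate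
23 | (1S,2E)-3-iodo-1-[(2S,3R)-4-methylidene-2-[(2E)-2-methyl-5-oxopent-2-en-1-yl]-5-oxooxolan-3-yl]but-2-ene-1,4-diyl bis(3-methylbutanoate) | C=C1C(=O)O[C@@H](C/C(C)=C/CC=O)[C@@H]1[C@H](OC(=O)CC(C)C)/C=C(/I)COC(=O)CC(C)C | intermediate (key-step precursor)
24 | (1(10)E,3R,4E,6R,7R,8S)-3-hydroxy-6,15-bis[(3-methylbutanoyl)oxy]germacra-1(10),4,11(13)-trien-12,8-olide | C=C1C(=O)O[C@H]2C/C(C)=C/C[C@@H](O)/C(COC(=O)CC(C)C)=C/[C@@H](OC(=O)CC(C)C)[C@H]12 | target

**Step count**
Total: 15 steps. Longest linear sequence: 13 steps (steps 1–7 and 10–15); steps 8–9 form the two-step side branch to ynal 17.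

**Steps most likely to fail**

Step 15 (macrocyclisation). The alkenylchromium may add to the C3 aldehyde with poor facial selectivity, or the ligand-bound chromium may react so slowly that protodeiodination and intermolecular coupling compete. The fallback moves the control of C3 out of the C–C bond-forming step. Starting from 23, the ring is closed without ligand (CrCl2, catalytic NiCl2, DMSO, high dilution), which should give 24 together with its C3 epimer, (3S)-3-epi-24 F1. The mixture is oxidised with Dess–Martin periodinane to the C3 enone, 3-oxo-germacradienolide F2. Reagent-controlled 1,2-reduction with (S)-2-methyl-CBS-oxazaborolidine and catecholborane at −78 °C then returns to 24.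

Step 10 (chromium Barbier allylation). The small alkynyl group may be tolerated in the axial position of the chair, which would erode facial selectivity at C6. The fallback makes the step stereoconvergent. Starting from 13 and 17, the Barbier reaction is run as described and the C6 epimer of 18, (4R)-carbinol F3, is separated. F3 is esterified with 3-methylbutanoic acid under Mitsunobu conditions (PPh3, DIAD, toluene, 0 °C) with inversion at C6, which returns to 19; the correct epimer 18 reaches 19 by step 11.

Step 12 (hydrostannation/iodination). Tin may be delivered to C5 as well as C4, because both alkyne carbons carry an acyloxy-bearing carbon and only sterics distinguish them; zerovalent palladium may also ionise the propargylic esters. The fallback adds a free hydroxyl as a second regiocontrol element.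
- Starting from 13, the Barbier reaction is run with 4-[(tert-butyldimethylsilyl)oxy]but-2-ynal F4 (Dess–Martin oxidation of commercial 4-[(tert-butyldimethylsilyl)oxy]but-2-yn-1-ol) to give the C6 alcohol with a C15 silyl ether F5.
- Acylation with 15 gives the C6 isovalerate F6.
- PPTS in MeOH removes the primary tert-butyldimethylsilyl group selectively and gives the free C15 propargylic alcohol F7.
- Hydrostannation (Bu3SnH, PdCl2(PPh3)2) is then directed to C4 by both the free primary hydroxyl and sterics, giving the C4 stannane F8; iodine converts it into the iodo alcohol F9.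
- Acylation of F9 with 15 returns to 21.

**Further compounds**
F1 | step 15 | (3S)-3-epi-24, C3 epimer of the target | C=C1C(=O)O[C@H]2C/C(C)=C/C[C@H](O)/C(COC(=O)CC(C)C)=C/[C@@H](OC(=O)CC(C)C)[C@H]12
F2 | step 15 | C3 ketone (3-oxo analogue of 24) | C=C1C(=O)O[C@H]2C/C(C)=C/CC(=O)/C(COC(=O)CC(C)C)=C/[C@@H](OC(=O)CC(C)C)[C@H]12
F3 | step 10 | C6 epimer of 18 | C=C1C(=O)O[C@@H](C/C(C)=C/CCO[Si](c2ccccc2)(c2ccccc2)C(C)(C)C)[C@@H]1[C@@H](O)C#CCOC(=O)CC(C)C
F4 | step 12 | 4-[(tert-butyldimethylsilyl)oxy]but-2-ynal | O=CC#CCO[Si](C)(C)C(C)(C)C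
F5 | step 12 | analogue of 18 with a C15 tert-butyldimethylsilyl ether | C=C1C(=O)O[C@@H](C/C(C)=C/CCO[Si](c2ccccc2)(c2ccccc2)C(C)(C)C)[C@@H]1[C@H](O)C#CCO[Si](C)(C)C(C)(C)C
F6 | step 12 | C6 isovalerate of F5 | C=C1C(=O)O[C@@H](C/C(C)=C/CCO[Si](c2ccccc2)(c2ccccc2)C(C)(C)C)[C@@H]1[C@H](OC(=O)CC(C)C)C#CCO[Si](C)(C)C(C)(C)C
F7 | step 12 | C6 isovalerate with free C15 propargylic alcohol | C=C1C(=O)O[C@@H](C/C(C)=C/CCO[Si](c2ccccc2)(c2ccccc2)C(C)(C)C)[C@@H]1[C@H](OC(=O)CC(C)C)C#CCO
F8 | step 12 | C4 tributylstannyl alkene with free C15 alcohol | C=C1C(=O)O[C@@H](C/C(C)=C/CCO[Si](c2ccccc2)(c2ccccc2)C(C)(C)C)[C@@H]1[C@H](OC(=O)CC(C)C)/C=C(/[Sn](CCCC)(CCCC)CCCC)CO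
F9 | step 12 | C4 (E)-iodoalkene with free C15 alcohol | C=C1C(=O)O[C@@H](C/C(C)=C/CCO[Si](c2ccccc2)(c2ccccc2)C(C)(C)C)[C@@H]1[C@H](OC(=O)CC(C)C)/C=C(/I)CO
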